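The ratio to look at first in this flask is that of the charges, J against Z: 2.00%.

Z 20 mM (fed, over 3.0 s); J 0.400 mM; time 5.0 min

    Z ⇌ X (K1 = 0.424, k1 = 0.203 s⁻¹)
    Z ⇌ Q (K2 = 0.477, k2 = 0.103 s⁻¹)
    Q ⇌ L (K3 = 1.5, k3 = 0.127 s⁻¹)
    L ⇌ D (K4 = 0.40, k4 = 0.0618 s⁻¹)
    L ⇌ Z (k5 = 0.608 s⁻¹)
    J + X → J.X (k6 = 58.7 M⁻¹ s⁻¹)

- what has gone from Z into another species counts as reacted, even if it can come back
- the reaction counts as stopped when no species that holds the Z changes by six tenths of a point or more over the second half of the time
- run time (flask): 5.0 min

- which holds at 5.0 min: what has brought the reaction to rest, or that it has not come to rest (forward and back rates have come level / it is still moving / all of Z has reacted)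
- conversion of Z at 5.0 min
- amount of D at 5.0 min, in percent of the Z charged

**Examiner:** Which clock do you read first?

**Candidate:** The reversible steps. L and D relax by their own step with a half-life of 3.20 s, far shorter than the run of 5.0 min, so I expect Z, X, Q, L and D to reach equilibrium early. Take Z as one and weigh each other species by the product of equilibrium constants along its path from Z. Z, X, Q, L and D then sum to 2.90.

**Examiner:** But J + X → J.X runs one way. Doesn't it drain that pool?

**Candidate:** It takes one Z for each J, and J is the limiting reagent, 0.400 mM against 20 mM of Z. With c(X) near its pool value of 2.92 mM, J has a half-life of 4.04 s, far shorter than the run. So control changes hands when J is used up: before that the rate of trapping counts, and afterwards the closed pool, which is thermodynamic control.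

**Examiner:** Does the route from L straight back to Z upset the pool?

**Candidate:** No. Its equilibrium constant is the reciprocal of the product along Z to Q to L, so the loop closes on the same ratios.

**Examiner:** Your numbers?

**Candidate:** I carry the pool share of D, the fraction of the reversible pool standing as D at equilibrium, its weight divided by the sum: 9.86%. The pool holds 98.0% of the charge. So I reckon D at 9.66% of the charge and conversion at 66.2%, with the state at the end: forward and back rates have come level.

The forecast stands on the same ground and gives the same figures: forward and back rates have come level, conversion 66.2%, D 9.66%. Its reasoning is that “J should be used up early by the abundant X”.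

The simulated flask gives at 5.00 min: forward and back rates have come level, conversion 66.2%, D 9.66%.

In this flask J stands at 0% of its charge and J.X at 2.00% of the Z charged. The neighbouring flask has the same recipe but 0.16 mM of J. I apply the same share to a pool of 99.2% of the charge, which gives D at 9.78%. The simulated neighbouring flask holds J at 0% of its charge and J.X at 0.800% of the Z charged, with conversion 65.8% and D at 9.78%.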